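The readings are simulated on assumed constants; the scatter is artificial.

I wanted to know which flask ends with more target after its time: Wednesday's, held cold, or Saturday's, with more protic impurity but warmed partway through.

in all of them: substrate 0.051 M; partner 0.0612 M
- dawn: protic impurity 0.0040 M; temperature −5 °C; run made earlier
- winter: protic impurity 0.018 M; temperature 20 °C; run made earlier
- Wednesday's: protic impurity 0.00600 M; at 0 °C throughout; time 3.0 min
- Saturday's: protic impurity 0.0255 M; at 0 °C until 50 s, from then on at 40 °C; time 3.0 min

- dawn (time / s: target / %, substrate / %): 25.0: 3, 94; 50.0: 9, 90; 80.0: 13, 85; 90.0: 18, 81; 120: 21, 79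
- winter (time / s: target / %, substrate / %): 10.0: 8, 94; 12.0: 9, 91; 20.0: 19, 81; 30.0: 24, 76; 40.0: 26, 70

(readings scatter by 1.5 percentage points)

- which one finishes higher in amount of target, in percent of the substrate charged ("neither" within 2 percentage points) (Wednesday's / Saturday's / neither)
- amount of target at the end, in percent of the substrate charged, Wednesday's
- amount of target at the end, in percent of the substrate charged, Saturday's

- steps thought possible: partner + protic impurity -> quenched reagent; substrate + partner -> target

I reckoned with a partner budget: partner charged minus protic impurity charged, over substrate charged. Each step takes one partner, so this is the ceiling on target once the impurity has been quenched. Saturday's budget was 70.0 % and Wednesday's 108 %, so partner is the limiting reagent on Saturday's and substrate on Wednesday's.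

The earlier runs seemed to contradict this. The winter run had the smaller budget, 84.7 % against 112 %, yet it showed 26 % at 40.0 s, while the dawn run showed 21 % at 120 s. But a ceiling is not a pace. For similar target, 18 % against 19 %, the dawn run needed 4.50 times as long, as far as these readings show.

So I carried the pace over. The dawn pace over Wednesday's 3.0 min gave 31.5 %, and 0 °C is somewhat warmer, so I put Wednesday's a little above that, below its ceiling. The winter pace, read at 20 °C and carried over Saturday's 130 s at 40 °C, gave 84.5 %, more than the budget, so I put Saturday's at its budget.

The forecast chose Saturday's, with 35 % (29 % to 42 %) for Wednesday's and 64 % (54 % to 71 %) for Saturday's, on the ground that “the partner is nearly used up”, and its Saturday's figure stood below mine.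

The flasks gave 36.9 % on Wednesday's and 70.1 % on Saturday's, so Saturday's finished higher.

    partner + protic impurity → quenched reagent (k = 0.630 L mol⁻¹ s⁻¹, Ea = 39.0 kJ mol⁻¹)
    substrate + partner → target, rate k2*[substrate]*[partner]^0.5 (k = 0.0120 L⁰·⁵ mol⁻⁰·⁵ s⁻¹, Ea = 41.0 kJ mol⁻¹)
    (constants at 0 °C)

Saturday's stopped at its budget, with partner at 0 % of its charge and substrate at 29.9 %, and it still stood at 70.1 % after 30.0 min. Wednesday's, given Saturday's temperature programme, gave 89.9 % instead of 36.9 %, so the difference in temperature programme was the main reason for the gap between the two. A neighbour of Saturday's with 0.010 M of protic impurity had a budget of 100 %. It ended at 87.7 %, with 11 % of its partner still there.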